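Assumption: the acyl chain is read as thirteen carbons with sulfur on C13, and 5, 6 and 14 are taken as catalogue compounds; the target has no stereocentre.
Check of the structures: precursor 8 and cycloaddition product 10 map atom for atom onto ring A (pyrone C3 becomes C1, the alkyne carbons become C2 and C3, pyrone C6, C5 and C4 become C4, C5 and C6), so no correction was needed. The bridged adduct between them is entered as 9.

## Structural features

Echinoclathrine B (17) is an achiral biaryl. Benzene ring A carries a phenolic hydroxyl on C1, an anilide nitrogen on C2 and C4 of a 2-methylpyridine (ring B) on C3, while C4, C5 and C6 are unsubstituted CH. The nitrogen is acylated by an unbranched thirteen-carbon chain whose far end (C13) bears an S-acetyl thioester. With no stereocentre, the problem is one of regiochemistry and chemoselectivity. The fragile groups are the thioacetate (cleaved by hydroxide, amines and hydrides, and a source of thiol that poisons palladium and copper catalysts), the 2-hydroxyanilide (prone to cyclodehydration to a benzoxazole in hot acid, and derived from an air-sensitive 2-aminophenol) and the basic, metal-binding pyridine. The real difficulty lies at C2: nitrogen must be placed between oxygen and the pyridyl group, and this doubly ortho-substituted aniline must then be acylated on nitrogen only. The key step exploits this contiguous O, N, aryl pattern next to three CH groups. C1 and C4 to C6 of ring A correspond to C3 to C6 of a 3-oxy-2-pyrone, and C2 and C3 correspond to the two carbons of a pyridyl ynamide. The O–C(=O)–N unit that tethers them becomes a benzoxazolone carbonyl that is later excised.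

## Logic of the disconnections

17 to 13 and 15 (through 16). The bond cut is the amide bond between the ring A nitrogen and C1 of the chain. It is the only link between the two halves, and cutting it last keeps the thioester away from hydroxide, hot acid and copper. The aromatic core and the chain become independent fragments. The forward step must acylate a 2,6-disubstituted aniline on nitrogen in the presence of a free phenol, a pyridine and a thioester, which is why 15 is activated as 16 and the medium is buffered with bicarbonate.

15 to 14. The bond cut is C13–S. A primary bromide and a soft sulfur nucleophile are the simplest pairing, and the fragment falls back to a bromo acid of the right length. The nucleophile must be weakly basic so that the carboxylic acid needs no protection.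

13 to 11 (through 12) to 10. In the forward sense the two bonds from the oxazolone carbonyl to the C1 oxygen and the C2 nitrogen are broken, preceded by the N–CH2 bond to the 4-methoxybenzyl group. The cyclic carbamate is what the cycloaddition delivers, and it shields the oxidation-prone aminophenol until the penultimate stage. The benzyl group is there because an ynamide nitrogen must be fully substituted. The forward steps need an acidolysis that does not re-alkylate ring A (hence a cation scavenger) and a hydroxide opening run with exclusion of air.

10 to 8 (through 9). The bonds cut are ring A C1–C2 and C3–C4, with CO2 re-inserted across C1 and C4. This removes the whole regiochemical problem at once, because the tether allows only one orientation of the alkyne over the diene. The trisubstituted benzene and its fused oxazolone reduce to a pyrone, a carbamate and an arylalkyne, and two rings form in one operation. The forward step must reach the less favoured carbamate rotamer, which calls for high temperature and high dilution, and the ynamide must survive those conditions.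

8 to 7 and 4. The bond cut is N–C(sp). Copper-catalysed amidation of a bromoalkyne is the standard ynamide construction and joins two fragments of similar complexity. The NH carbamate carries a good enolate-type leaving group on oxygen, so the base must be mild and heterogeneous to avoid elimination to the isocyanate, and the pyridine must not sequester the copper.

7 to 5 and 6. The bond cut is the carbamate O–C(=O) bond, formed forward by addition of the hydroxyl of 5 across the N=C of 6. The step is atom-economic and needs no protecting group. Only a catalytic amount of base should be used, so that the pyrone is not exposed to free pyranolate for long.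

4 to 3 to 1 and 2. The bonds cut are C(sp)–Br (made from C–Si) and the pyridine C4–C(sp) bond. A silyl-capped alkyne is coupled and then converted directly into the bromoalkyne, so the unstable terminal ethynylpyridine is never isolated. The bromination must leave the picoline methyl and the pyridine ring untouched.

## Other disconnections considered

Alternative 1: Ring A is kept as a preformed benzene, and the C3–pyridine bond and the C2–N bond are cut together.
- Forward step: 3-fluoroanisole A1 is lithiated between fluorine and methoxy with a secondary alkyllithium and loses LiF to give an aryne. The aryne is attacked at its distal carbon by (2-methylpyridin-4-yl)magnesium chloride A2, made from 1 by halogen–magnesium exchange. The resulting aryl–magnesium species at C2 is quenched with a sulfonyl azide to give 4-(2-azido-3-methoxyphenyl)-2-methylpyridine A3.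
- In its favour: two ring A bonds form in one flask from three simple components. The methoxy group should steer the nucleophile to the distal aryne carbon by induction. Azide reduction and ether cleavage would reach 13 in about three steps, against seven for the chosen plan, so on step economy this alternative is clearly the better.
- Against it here: the picoline methyl protons of A2 are acidic toward the alkyllithium and the aryl anions. The pyridine nitrogen and the lithiated A1 are competing aryne traps. The hindered 2,6-disubstituted aryl–magnesium species must transfer cleanly to the azide reagent. The methyl ether needs a Lewis-acid cleavage that has to precede introduction of the thioester.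
- Comparison: regiochemistry rests on an electronic bias, whereas in the chosen plan the tether of 8 allows only one orientation. Neither plan has a stereochemical issue, so they are equal there. Alternative 1 is shorter and more convergent, but it depends on the compatibility of several strongly basic species in one flask.

Alternative 2: The ring A C1–O bond is cut, and the oxygen is introduced by C–H oxidation at the end.
- Forward step: 13-bromo-N-[2-(2-methylpyridin-4-yl)phenyl]tridecanamide A4, obtained from 1 by cross-coupling to a 2-arylaniline and acylation with the chloride of 14, is oxidised at constant current at a graphite anode in a fluorinated alcohol. The amide oxygen closes onto the free ortho carbon to give 2-(12-bromododecyl)-4-(2-methylpyridin-4-yl)-1,3-benzoxazole A5. Hydrolytic opening of the oxazole to the hydroxy anilide and thioacetate displacement would finish the synthesis.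
- In its favour: the chain is attached to a simple aniline with no phenol present, so the N- versus O-acylation question of the chosen plan does not arise; on this point the alternative is the better. It uses no protecting group, and at about five steps it is also ahead on step count.
- Against it here: the anilide ring is deactivated by the ortho pyridyl group, which is protonated or hydrogen-bonded in the medium, so a high potential would be needed. The position para to nitrogen is open to coupling or solvent capture. The partial hydrolysis of A5 must stop at the amide and not run on to 13.
- Comparison: the site of C–O bond formation is not enforced by the substrate beyond the blocking of one ortho position, whereas the cycloaddition fixes all three substituents by connectivity. The alternative builds no ring that remains in the target, while the chosen plan builds ring A itself.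

Alternative 3: The C2–N bond and the bond from the amide carbonyl to the chain are cut.
- Forward step: 2-methoxy-6-(2-methylpyridin-4-yl)benzoyl azide A6, from the corresponding 2,6-disubstituted benzoic acid, is heated to give 4-(2-isocyanato-3-methoxyphenyl)-2-methylpyridine A7 by aryl migration. A7 is captured in the same flask by dodec-11-en-1-ylmagnesium bromide A8 to give N-[2-methoxy-6-(2-methylpyridin-4-yl)phenyl]tridec-12-enamide A9. Ether cleavage and radical anti-Markovnikov addition of a thioacid to the terminal alkene would follow.
- In its favour: the hindered amide is made by C–C bond formation at an unhindered isocyanate carbon instead of by acylating a crowded aniline, which is better than the chosen plan on that point. The Curtius migration places nitrogen exactly where the carboxyl carbon was, so its regiochemical security equals that of the tether. The thiol–ene step brings sulfur in last under neutral conditions.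
- Against it here: the Grignard reagent meets a basic pyridine with acidic methyl protons. The ether cleavage must tolerate a terminal alkene and an amide and must come before the thioester. The radical addition has to run in the presence of a free phenol, which can retard radical chains.
- Comparison: the step count (about six) is equal to or slightly better than that of the chosen plan. The alternative depends on a preformed 1,2,3-trisubstituted benzoic acid, whereas the chosen plan creates that pattern from acyclic and heterocyclic pieces.

Key step: step 5

## Route

Step 1
Reactants: 1 4-bromo-2-methylpyridine; 2 ethynyl(trimethyl)silane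
Product: 3 2-methyl-4-[(trimethylsilyl)ethynyl]pyridine
Conditions: Pd(PPh3)2Cl2 (2 mol %), CuI (4 mol %), Et3N, THF, 50 °C
Reagents that add atoms: none
Why: Sonogashira coupling; the electron-poor 4-bromopyridine undergoes oxidative addition readily, and the silyl cap prevents alkyne homocoupling and gives a storable alkyne.

Step 2
Reactants: 3 2-methyl-4-[(trimethylsilyl)ethynyl]pyridine
Product: 4 4-(bromoethynyl)-2-methylpyridine
Conditions: NBS, AgNO3 (20 mol %), acetone, rt, dark
Reagents that add atoms: N-bromosuccinimide, O=C1CCC(=O)N1Br
Why: Silver-catalysed desilylative bromination of a trimethylsilyl alkyne; the C–Si bond is exchanged for C–Br in one operation, so the unstable terminal ethynylpyridine is never handled, and ionic conditions in the dark leave the picoline methyl alone.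

Step 3
Reactants: 5 3-hydroxy-2H-pyran-2-one; 6 4-methoxybenzyl isocyanate
Product: 7 2-oxo-2H-pyran-3-yl N-(4-methoxybenzyl)carbamate
Conditions: Et3N (5 mol %), CH2Cl2, 0 °C to rt
Reagents that add atoms: none
Why: Base-catalysed carbamoylation, the addition of an enolic hydroxyl across an isocyanate; it is atom-economic, and the catalytic amine keeps the pyranolate concentration low while the addition is favoured at room temperature.

Step 4
Reactants: 7 2-oxo-2H-pyran-3-yl N-(4-methoxybenzyl)carbamate; 4 4-(bromoethynyl)-2-methylpyridine
Product: 8 2-oxo-2H-pyran-3-yl N-(4-methoxybenzyl)-N-[(2-methylpyridin-4-yl)ethynyl]carbamate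
Conditions: CuSO4·5H2O (10 mol %), 1,10-phenanthroline (20 mol %), K3PO4, toluene, 65 °C
Reagents that add atoms: none
Why: Copper-catalysed N-alkynylation of a carbamate with a 1-bromoalkyne (Ullmann-type amidation); the insoluble phosphate base in toluene at moderate temperature is chosen to limit E1cB fragmentation of the O-pyranyl carbamate, and the fully substituted product can no longer fragment in that way.

Step 5
Reactants: 8 2-oxo-2H-pyran-3-yl N-(4-methoxybenzyl)-N-[(2-methylpyridin-4-yl)ethynyl]carbamate
Product: 10 3-(4-methoxybenzyl)-4-(2-methylpyridin-4-yl)-1,3-benzoxazol-2(3H)-one, via bridged lactone cycloadduct 9 (not isolated)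
Conditions: o-dichlorobenzene (0.01 M), BHT (cat.), 170 °C, Ar
Reagents that add atoms: none
Why: Proposed new method: a thermal intramolecular [4+2] cycloaddition in which the 3-oxy-2-pyrone of 8 acts as the diene (C3 to C6) and the tethered ynamide triple bond as the dienophile should give the bicyclo[2.2.2]octadiene lactone 9, which loses CO2 by retro-[4+2] under the same conditions and leaves ring A aromatic; the closest known reaction types are Diels–Alder reactions of 2-pyrones with alkynes followed by CO2 extrusion and intramolecular [4+2] cycloadditions of tethered ynamides. The benzene ring is closed by the cycloaddition itself, from four pyrone carbons and two alkyne carbons with new bonds ring A C1–C2 and C3–C4. The oxazolone ring is closed at the same moment as the five-membered ring of a type 1 intramolecular Diels–Alder reaction, the three-atom O–C(=O)–N link joining the diene terminus to the proximal alkyne carbon. No stereocentre remains, because the two bridgehead centres of 9 are fixed relative to each other by the bicycle and vanish when CO2 leaves. The selectivity required is regiochemical and is secured by the tether, since only the nitrogen-bearing alkyne carbon can reach pyrone C3, which delivers the pyridyl-bearing carbon to C6. The carbamate must adopt the less favoured rotamer with both the N-alkynyl and the O-pyranyl group anti to the carbonyl oxygen, hence the high temperature; high dilution suppresses bimolecular addition, and the N-substituent carries no allyl or propargyl unit that could divert the ynamide by a sigmatropic shift.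

Step 6
Reactants: 10 3-(4-methoxybenzyl)-4-(2-methylpyridin-4-yl)-1,3-benzoxazol-2(3H)-one
Product: 11 4-(2-methylpyridin-4-yl)-1,3-benzoxazol-2(3H)-one
Conditions: CF3CO2H, anisole, 75 °C; then aq NaHCO3
Reagents that add atoms: none
Why: Acidolysis of the N-benzylic bond (SN1-type); the benzoxazolone is a good neutral leaving group, the 4-methoxybenzyl cation is intercepted by anisole in a Friedel–Crafts alkylation, and the protonated pyridine is a spectator.

Step 7
Reactants: 11 4-(2-methylpyridin-4-yl)-1,3-benzoxazol-2(3H)-one
Product: 13 2-amino-3-(2-methylpyridin-4-yl)phenol, via aryl carbamic acid 12 (not isolated)
Conditions: NaOH (2 M aq), EtOH, reflux, Ar; then AcOH to pH 7–8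
Reagents that add atoms: none
Why: Alkaline hydrolysis of a cyclic aryl carbamate; hydroxide attacks the carbonyl with the phenoxide as leaving group, and the carbamate 12 loses its carbonyl as carbonate. Air is excluded because the 2-aminophenol is easily oxidised.

Step 8
Reactants: 14 13-bromotridecanoic acid
Product: 15 13-(acetylsulfanyl)tridecanoic acid
Conditions: KSAc, DMF, rt
Reagents that add atoms: potassium thioacetate (KSAc), CC(=O)[S-].[K+]
Why: SN2 displacement of a primary bromide by thioacetate, a soft and weakly basic nucleophile, so the free carboxylic acid needs no protection.

Step 9
Reactants: 15 13-(acetylsulfanyl)tridecanoic acid; 13 2-amino-3-(2-methylpyridin-4-yl)phenol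
Product: 17 echinoclathrine B (S-(13-{[2-hydroxy-6-(2-methylpyridin-4-yl)phenyl]amino}-13-oxotridecyl) ethanethioate), via acid chloride 16 (not isolated)
Conditions: (COCl)2, DMF (cat.), CH2Cl2, 0 °C to rt, evaporate; then 13, NaHCO3 (aq), THF, 0 °C to rt
Reagents that add atoms: none
Why: Acid chloride formation followed by Schotten–Baumann-type N-acylation; under bicarbonate the phenol stays protonated so the amine is the nucleophile, and any O-acyl product of a 2-aminophenol should pass its acyl group on to nitrogen by O-to-N shift. The thioester tolerates oxalyl chloride and a short exposure to cold bicarbonate.

## Compound list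

1 | 4-bromo-2-methylpyridine | Cc1cc(Br)ccn1 | starting material
2 | ethynyl(trimethyl)silane | C#C[Si](C)(C)C | starting material
3 | 2-methyl-4-[(trimethylsilyl)ethynyl]pyridine | Cc1cc(C#C[Si](C)(C)C)ccn1 | intermediate
4 | 4-(bromoethynyl)-2-methylpyridine | Cc1cc(C#CBr)ccn1 | intermediate
5 | 3-hydroxy-2H-pyran-2-one | O=C1OC=CC=C1O | starting material
6 | 4-methoxybenzyl isocyanate | COc1ccc(CN=C=O)cc1 | starting material
7 | 2-oxo-2H-pyran-3-yl N-(4-methoxybenzyl)carbamate | COc1ccc(CNC(=O)OC2=CC=COC2=O)cc1 | intermediate
8 | 2-oxo-2H-pyran-3-yl N-(4-methoxybenzyl)-N-[(2-methylpyridin-4-yl)ethynyl]carbamate | Cc1cc(C#CN(Cc2ccc(OC)cc2)C(=O)OC2=CC=COC2=O)ccn1 | intermediate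
9 | bridged lactone cycloadduct (not isolated): 2-oxabicyclo[2.2.2]octa-5,7-dien-3-one formed across pyrone C3 and C6, with the N-(4-methoxybenzyl)oxazol-2-one ring fused between the oxygen-bearing bridgehead and the adjacent alkene carbon, and the 2-methylpyridin-4-yl group on the other carbon of that alkene; racemic, one enantiomer written | O=C1O[C@H]2C=C[C@]1(OC(=O)N3Cc4ccc(OC)cc4)C3=C2c1ccnc(C)c1 | intermediate
10 | 3-(4-methoxybenzyl)-4-(2-methylpyridin-4-yl)-1,3-benzoxazol-2(3H)-one | Cc1cc(-c2cccc3oc(=O)n(Cc4ccc(OC)cc4)c23)ccn1 | intermediate
11 | 4-(2-methylpyridin-4-yl)-1,3-benzoxazol-2(3H)-one | Cc1cc(-c2cccc3oc(=O)[nH]c23)ccn1 | intermediate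
12 | [2-hydroxy-6-(2-methylpyridin-4-yl)phenyl]carbamic acid (not isolated; present as its sodium salt) | Cc1cc(-c2cccc(O)c2NC(=O)O)ccn1 | intermediate
13 | 2-amino-3-(2-methylpyridin-4-yl)phenol | Cc1cc(-c2cccc(O)c2N)ccn1 | intermediate
14 | 13-bromotridecanoic acid | OC(=O)CCCCCCCCCCCCBr | starting material
15 | 13-(acetylsulfanyl)tridecanoic acid | CC(=O)SCCCCCCCCCCCCC(=O)O | intermediate
16 | 13-(acetylsulfanyl)tridecanoyl chloride (not isolated) | CC(=O)SCCCCCCCCCCCCC(=O)Cl | intermediate
17 | echinoclathrine B, S-(13-{[2-hydroxy-6-(2-methylpyridin-4-yl)phenyl]amino}-13-oxotridecyl) ethanethioate | CC(=O)SCCCCCCCCCCCCC(=O)Nc1c(O)cccc1-c1ccnc(C)c1 | target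

## Step count and risks

Total step count: 9. Longest linear sequence: 7 steps (steps 1, 2, 4, 5, 6, 7 and 9); steps 3 and 8 are side branches.

Least certain steps:

**Step 5 (key step).** The most likely failure is that the carbamate does not populate the rotamer needed for ring closure fast enough. Bimolecular cycloaddition, hydration of the ynamide by traces of water, or acyl transfer from the aryl carbamate to a pyridine nitrogen could then outrun the intramolecular reaction. The strain of forming a five-membered ring fused to the bicyclic transition state adds to the barrier.

The fallback uses known cross-coupling chemistry and gives up the de novo construction of ring A. It sets out from 1, which is borylated (B2pin2, Pd(dppf)Cl2, KOAc, dioxane, 90 °C) to 2-methyl-4-(4,4,5,5-tetramethyl-1,3,2-dioxaborolan-2-yl)pyridine F1. Suzuki–Miyaura coupling of F1 with 2-amino-3-bromophenol F2 (Pd(OAc)2, SPhos, K3PO4, dioxane/water, 90 °C, Ar) should give the aminophenol directly. The fallback comes back to the route at 13.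

**Step 4.** The most likely failure is base-induced E1cB fragmentation of 7 into the isocyanate and the pyranolate before the N–Cu bond forms, because the pyranyl oxygen is a good leaving group. Binding of copper by the pyridine or the pyranolate, and hydration of the product ynamide on work-up, are further risks.

The fallback replaces the electrophilic bromoalkyne and inorganic base by an oxidative coupling of a nucleophilic acetylide at room temperature. It sets out from 3, which is desilylated (K2CO3, MeOH, rt) to 4-ethynyl-2-methylpyridine F3. F3 is converted with CuI in aqueous NH3/EtOH into [(2-methylpyridin-4-yl)ethynyl]copper F4. F4 is then coupled with 7 under O2 (1 atm) with TMEDA in MeCN at rt. The fallback comes back to the route at 8.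

**Step 6.** The most likely failure is incomplete cleavage of the N-benzylic bond, or re-attachment of the benzyl cation to the carbocycle by Friedel–Crafts alkylation if the scavenger is outcompeted.

The fallback changes the order and the mode of cleavage. It sets out from 10, which is opened with NaOH in aqueous EtOH at reflux under argon to 2-[(4-methoxybenzyl)amino]-3-(2-methylpyridin-4-yl)phenol F5. The N-benzyl group of this secondary aniline is then removed by hydrogenolysis (H2, Pd(OH)2/C, EtOH, AcOH, rt). The fallback comes back to the route at 13 and bypasses 11.

**Step 9.** The most likely failure is competing acylation of the phenol oxygen, or double acylation, because the amine is flanked by two ortho substituents. Slow hydrolysis or aminolysis of the thioester is possible if the reaction has to be prolonged.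

The fallback moves C–S bond formation to the end, so that over-acylation can be corrected while no thioester is present. It sets out from 14 and 13. Acid 14 is converted ((COCl)2, DMF (cat.), CH2Cl2) into 13-bromotridecanoyl chloride F6, which is used in slight excess on 13 (NaHCO3, THF/water, 0 °C). Any aryl ester is cleaved by brief K2CO3/MeOH at 0 °C to leave 13-bromo-N-[2-hydroxy-6-(2-methylpyridin-4-yl)phenyl]tridecanamide F7. F7 is then treated with KSAc in DMF at rt. The fallback comes back to the route at 17.

## Further compounds

F1 | step 5 | 2-methyl-4-(4,4,5,5-tetramethyl-1,3,2-dioxaborolan-2-yl)pyridine | Cc1cc(B2OC(C)(C)C(C)(C)O2)ccn1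
F2 | step 5 | 2-amino-3-bromophenol | Nc1c(O)cccc1Br
F3 | step 4 | 4-ethynyl-2-methylpyridine | Cc1cc(C#C)ccn1
F4 | step 4 | [(2-methylpyridin-4-yl)ethynyl]copper | Cc1cc(C#C[Cu])ccn1
F5 | step 6 | 2-[(4-methoxybenzyl)amino]-3-(2-methylpyridin-4-yl)phenol | COc1ccc(CNc2c(O)cccc2-c2ccnc(C)c2)cc1
F6 | step 9 | 13-bromotridecanoyl chloride | ClC(=O)CCCCCCCCCCCCBr
F7 | step 9 | 13-bromo-N-[2-hydroxy-6-(2-methylpyridin-4-yl)phenyl]tridecanamide | Cc1cc(-c2cccc(O)c2NC(=O)CCCCCCCCCCCCBr)ccn1
A1 | alternative 1 | 3-fluoroanisole | COc1cccc(F)c1
A2 | alternative 1 | (2-methylpyridin-4-yl)magnesium chloride | Cc1cc([Mg]Cl)ccn1
A3 | alternative 1 | 4-(2-azido-3-methoxyphenyl)-2-methylpyridine | COc1cccc(-c2ccnc(C)c2)c1N=[N+]=[N-]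
A4 | alternative 2 | 13-bromo-N-[2-(2-methylpyridin-4-yl)phenyl]tridecanamide | Cc1cc(-c2ccccc2NC(=O)CCCCCCCCCCCCBr)ccn1
A5 | alternative 2 | 2-(12-bromododecyl)-4-(2-methylpyridin-4-yl)-1,3-benzoxazole | Cc1cc(-c2cccc3oc(CCCCCCCCCCCCBr)nc23)ccn1
A6 | alternative 3 | 2-methoxy-6-(2-methylpyridin-4-yl)benzoyl azide | COc1cccc(-c2ccnc(C)c2)c1C(=O)N=[N+]=[N-]
A7 | alternative 3 | 4-(2-isocyanato-3-methoxyphenyl)-2-methylpyridine | COc1cccc(-c2ccnc(C)c2)c1N=C=O
A8 | alternative 3 | dodec-11-en-1-ylmagnesium bromide | C=CCCCCCCCCCC[Mg]Br
A9 | alternative 3 | N-[2-methoxy-6-(2-methylpyridin-4-yl)phenyl]tridec-12-enamide | COc1cccc(-c2ccnc(C)c2)c1NC(=O)CCCCCCCCCCC=C
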